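**Retrosynthetic overview**
- Butenolide (formed last, the only ring made for the target): a Seebach dioxolanone carrying a CH(Ph)C(=O)CO2Me arm on its quaternary carbon is opened by methoxide; the acetal carbonyl becomes the CO2Me group and the freed tertiary oxygen closes the 3-hydroxybutenolide, with the silyl groups removed in the same pot.
- C4–C5 bond (quaternary C5): visible-light photoredox coupling of a 5-bromo-1,3-dioxolan-4-one with the silyl enol ether of methyl phenylpyruvate; the tert-butyl acetal controls the face.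
- Aryl–CH2 bond of the diol side chain: nickel/photoredox coupling of the aryl iodide with an (R)-epoxy alcohol made from methyl (R)-glycidate, so the carbinol centre is bought.
- Dioxolanone: from 3-iodo-L-tyrosine by diazotisation with retention, then pivaldehyde acetalisation; the acetal centre is set by the tyrosine centre and later regenerates it.
- Ring order: temporary dioxolanone first (step 2), butenolide last (step 9); both benzene rings are bought.

Assumption: 3-iodo-L-tyrosine, methyl (R)-glycidate and methyl phenylpyruvate are taken as purchasable. C5 is the quaternary butenolide carbon (R in the target) and C4 the phenyl-bearing carbon.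

**Step 1**
Reactants: 1 3-iodo-L-tyrosine
Product: 2 (2S)-2-hydroxy-3-(4-hydroxy-3-iodophenyl)propanoic acid
Conditions: NaNO2, 1 M aq H2SO4, 0 °C to rt
Reagents that add atoms: water, O
Why: Diazotisation of the α-amino acid (hydroxy-de-amination) goes with net retention by neighbouring-carboxylate participation (double inversion), so the bought (S) centre is carried over unchanged.

**Step 2**
Reactants: 2 (2S)-2-hydroxy-3-(4-hydroxy-3-iodophenyl)propanoic acid
Product: 3 (2S,5S)-2-tert-butyl-5-(4-hydroxy-3-iodobenzyl)-1,3-dioxolan-4-one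
Conditions: tBuCHO, TsOH·H2O (cat.), H2SO4 (cat.), pentane/CH2Cl2, Dean–Stark reflux; crystallise the cis isomer
Reagents that add atoms: pivaldehyde, CC(C)(C)C=O
Why: Acid-catalysed acetalisation of the α-hydroxy acid (Seebach self-regeneration-of-stereocentres protocol) favours the 2,5-cis dioxolanone, so the new acetal centre is set by the tyrosine-derived centre; the cis isomer must be pure because only the acetal centre carries the information onward.

**Step 3**
Reactants: 4 methyl (2R)-oxirane-2-carboxylate (methyl (R)-glycidate)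
Product: 5 2-[(2R)-oxiran-2-yl]propan-2-ol
Conditions: MeMgCl (2.1 equiv), THF, −78 to −30 °C; aq NH4Cl
Reagents that add atoms: methylmagnesium chloride, C[Mg]Cl
Why: Double Grignard addition to the ester is faster than epoxide opening at low temperature with a chloride counter-ion, and the bought (R) centre is not touched.

**Step 4**
Reactants: 3 (2S,5S)-2-tert-butyl-5-(4-hydroxy-3-iodobenzyl)-1,3-dioxolan-4-one; 5 2-[(2R)-oxiran-2-yl]propan-2-ol
Product: 7 (2S,5S)-2-tert-butyl-5-{3-[(2R)-2,3-dihydroxy-3-methylbutyl]-4-hydroxybenzyl}-1,3-dioxolan-4-one, via iodohydrin 6 (not isolated)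
Conditions: NiBr2(MeOCH2CH2OMe) (10 mol %), 4,4'-di-tert-butyl-2,2'-bipyridine (12 mol %), 4CzIPN (2 mol %), NaI (0.5 equiv), Et3N (3 equiv), DMA, 450 nm LEDs, rt
Reagents that add atoms: none
Why: Nickel/photoredox reductive cross-electrophile coupling of an aryl iodide with a terminal aliphatic epoxide: iodide opens the epoxide at CH2, the primary radical from the iodohydrin is captured by the arylnickel species, and the C–C bond forms at CH2 so the carbinol centre keeps its (R) configuration.

**Step 5**
Reactants: 7 (2S,5S)-2-tert-butyl-5-{3-[(2R)-2,3-dihydroxy-3-methylbutyl]-4-hydroxybenzyl}-1,3-dioxolan-4-one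
Product: 8 (2S,5S)-2-tert-butyl-5-{3-[(2R)-3-methyl-2,3-bis(triethylsilyloxy)butyl]-4-(triethylsilyloxy)benzyl}-1,3-dioxolan-4-one
Conditions: Et3SiOTf (3.6 equiv), 2,6-lutidine (5 equiv), CH2Cl2, −78 to 0 °C
Reagents that add atoms: triethylsilyl trifluoromethanesulfonate, CC[Si](CC)(CC)OS(=O)(=O)C(F)(F)F
Why: Exhaustive silylation with the silyl triflate covers the phenol, the secondary and the tertiary hydroxyl in one operation, and 2,6-lutidine is too weak a base to enolise the lactone.

**Step 6**
Reactants: 8 (2S,5S)-2-tert-butyl-5-{3-[(2R)-3-methyl-2,3-bis(triethylsilyloxy)butyl]-4-(triethylsilyloxy)benzyl}-1,3-dioxolan-4-one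
Product: 10 (2R,5R)-5-bromo-2-tert-butyl-5-{3-[(2R)-3-methyl-2,3-bis(triethylsilyloxy)butyl]-4-(triethylsilyloxy)benzyl}-1,3-dioxolan-4-one, via lithium enolate 9 (not isolated)
Conditions: LiN(iPr)2 (1.1 equiv), THF, −78 °C; BrCCl2CCl2Br (1.2 equiv), −78 °C; cold pH 7 work-up, used at once
Reagents that add atoms: 1,2-dibromo-1,1,2,2-tetrachloroethane, BrC(Cl)(Cl)C(Cl)(Cl)Br
Why: Electrophilic bromination of the dioxolanone enolate is regiospecific for C5 (bromine enters anti to tert-butyl), and the acetal centre stores the stereochemical information while C5 is planarised again in step 8.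

**Step 7**
Reactants: 11 methyl phenylpyruvate (methyl 2-oxo-3-phenylpropanoate)
Product: 12 methyl (2Z)-2-(tert-butyldimethylsilyloxy)-3-phenylprop-2-enoate
Conditions: tBuMe2SiCl (1.2 equiv), Et3N, DMAP (cat.), CH2Cl2, 0 °C to rt
Reagents that add atoms: tert-butyldimethylsilyl chloride, CC(C)(C)[Si](C)(C)Cl
Why: Arylpyruvates are largely enolised, so simple O-silylation of the (Z)-enol gives the silyl enol ether.

**Step 8**
Reactants: 10 (2R,5R)-5-bromo-2-tert-butyl-5-{3-[(2R)-3-methyl-2,3-bis(triethylsilyloxy)butyl]-4-(triethylsilyloxy)benzyl}-1,3-dioxolan-4-one; 12 methyl (2Z)-2-(tert-butyldimethylsilyloxy)-3-phenylprop-2-enoate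
Product: 13 (2S,5R)-2-tert-butyl-5-(3-methoxy-2,3-dioxo-1-phenylpropyl)-5-{3-[(2R)-3-methyl-2,3-bis(triethylsilyloxy)butyl]-4-(triethylsilyloxy)benzyl}-1,3-dioxolan-4-one (epimers at the benzylic CH)
Conditions: fac-Ir(ppy)3 (1 mol %), 12 (3 equiv), MeCN (0.3 M), 450 nm LEDs, 0 °C to rt, argon; aq NaHCO3
Reagents that add atoms: none
Why: Proposed new method: a visible-light photoredox radical–polar crossover alkylation of a pyruvate silyl enol ether by a tertiary 5-bromo-1,3-dioxolan-4-one. Excited fac-Ir(ppy)3 reduces the activated C–Br bond to a planar captodative C5 radical, which adds to the CHPh terminus of the captodative alkene 12 on the face anti to the tert-butyl group (the benzyl group stays cis to tert-butyl, giving 5R, the C5 configuration of the target). The resulting α-silyloxy-α-ester radical is oxidised by tetravalent iridium (or by bromine-atom transfer from 10), and bromide removes the silyl group to leave the α-keto ester. The closest known reactions are photoredox couplings of α-bromo carbonyl compounds with silyl enol ethers to 1,4-dicarbonyls and the anti-selective trapping of dioxolanonyl radicals by allylstannanes; neither a tertiary bromodioxolanone nor a pyruvate enol ether has been used in this way, nor has a quaternary α-hydroxy acid centre been made by it.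

**Step 9**
Reactants: 13 (2S,5R)-2-tert-butyl-5-(3-methoxy-2,3-dioxo-1-phenylpropyl)-5-{3-[(2R)-3-methyl-2,3-bis(triethylsilyloxy)butyl]-4-(triethylsilyloxy)benzyl}-1,3-dioxolan-4-one
Product: 15 8''R,9''-diol versicolactone B (methyl (2R)-2-{3-[(2R)-2,3-dihydroxy-3-methylbutyl]-4-hydroxybenzyl}-4-hydroxy-5-oxo-3-phenyl-2,5-dihydrofuran-2-carboxylate), via bis-silyl butenolide 14 (not isolated)
Conditions: NaOMe (6 equiv), MeOH/THF, 0 °C, 2 h; then HCl/MeOH to pH 1, rt, 2 h
Reagents that add atoms: sodium methoxide, C[O-].[Na+]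
Why: Methoxide transesterifies the acyl-acetal carbonyl (Seebach acetal cleavage), releasing pivaldehyde and the tertiary alkoxide, which lactonises onto the keto-ester carbonyl to give the 3-hydroxybutenolide; excess base holds the keto ester as its enolate, which blocks retro-aldol loss of the quaternary centre, and the acid stage removes the remaining silyl ethers without creating or touching a stereocentre.

**Compound list**
1 | 3-iodo-L-tyrosine | N[C@@H](Cc1ccc(O)c(I)c1)C(=O)O | starting material
2 | (2S)-2-hydroxy-3-(4-hydroxy-3-iodophenyl)propanoic acid | O[C@@H](Cc1ccc(O)c(I)c1)C(=O)O | intermediate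
3 | (2S,5S)-2-tert-butyl-5-(4-hydroxy-3-iodobenzyl)-1,3-dioxolan-4-one | CC(C)(C)[C@@H]1OC(=O)[C@H](Cc2ccc(O)c(I)c2)O1 | intermediate
4 | methyl (2R)-oxirane-2-carboxylate | COC(=O)[C@H]1CO1 | starting material
5 | 2-[(2R)-oxiran-2-yl]propan-2-ol | CC(C)(O)[C@H]1CO1 | intermediate
6 | (2S)-1-iodo-3-methylbutane-2,3-diol | CC(C)(O)[C@H](O)CI | intermediate (not isolated)
7 | (2S,5S)-2-tert-butyl-5-{3-[(2R)-2,3-dihydroxy-3-methylbutyl]-4-hydroxybenzyl}-1,3-dioxolan-4-one | CC(C)(C)[C@@H]1OC(=O)[C@H](Cc2ccc(O)c(C[C@@H](O)C(C)(C)O)c2)O1 | intermediate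
8 | (2S,5S)-2-tert-butyl-5-{3-[(2R)-3-methyl-2,3-bis(triethylsilyloxy)butyl]-4-(triethylsilyloxy)benzyl}-1,3-dioxolan-4-one | CC(C)(C)[C@@H]1OC(=O)[C@H](Cc2ccc(O[Si](CC)(CC)CC)c(C[C@@H](O[Si](CC)(CC)CC)C(C)(C)O[Si](CC)(CC)CC)c2)O1 | intermediate
9 | lithium enolate of 8 (lithium (2S)-2-tert-butyl-5-(arylmethyl)-1,3-dioxol-4-olate) | [Li+].CC(C)(C)[C@@H]1OC([O-])=C(Cc2ccc(O[Si](CC)(CC)CC)c(C[C@@H](O[Si](CC)(CC)CC)C(C)(C)O[Si](CC)(CC)CC)c2)O1 | intermediate (not isolated)
10 | (2R,5R)-5-bromo-2-tert-butyl-5-{3-[(2R)-3-methyl-2,3-bis(triethylsilyloxy)butyl]-4-(triethylsilyloxy)benzyl}-1,3-dioxolan-4-one | CC(C)(C)[C@@H]1OC(=O)[C@](Br)(Cc2ccc(O[Si](CC)(CC)CC)c(C[C@@H](O[Si](CC)(CC)CC)C(C)(C)O[Si](CC)(CC)CC)c2)O1 | intermediate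
11 | methyl phenylpyruvate (methyl 2-oxo-3-phenylpropanoate) | COC(=O)C(=O)Cc1ccccc1 | starting material
12 | methyl (2Z)-2-(tert-butyldimethylsilyloxy)-3-phenylprop-2-enoate | COC(=O)/C(O[Si](C)(C)C(C)(C)C)=C/c1ccccc1 | intermediate
13 | (2S,5R)-2-tert-butyl-5-(3-methoxy-2,3-dioxo-1-phenylpropyl)-5-{3-[(2R)-3-methyl-2,3-bis(triethylsilyloxy)butyl]-4-(triethylsilyloxy)benzyl}-1,3-dioxolan-4-one (epimers at the benzylic CH) | CC(C)(C)[C@@H]1OC(=O)[C@](C(c3ccccc3)C(=O)C(=O)OC)(Cc2ccc(O[Si](CC)(CC)CC)c(C[C@@H](O[Si](CC)(CC)CC)C(C)(C)O[Si](CC)(CC)CC)c2)O1 | intermediate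
14 | methyl (2R)-2-{3-[(2R)-3-methyl-2,3-bis(triethylsilyloxy)butyl]-4-hydroxybenzyl}-4-hydroxy-5-oxo-3-phenyl-2,5-dihydrofuran-2-carboxylate | COC(=O)[C@]1(Cc2ccc(O)c(C[C@@H](O[Si](CC)(CC)CC)C(C)(C)O[Si](CC)(CC)CC)c2)OC(=O)C(O)=C1c1ccccc1 | intermediate (not isolated)
15 | 8''R,9''-diol versicolactone B | COC(=O)[C@]1(Cc2ccc(O)c(C[C@@H](O)C(C)(C)O)c2)OC(=O)C(O)=C1c1ccccc1 | target

**Step count**
Total steps: 9. Longest linear sequence: 7 (steps 1, 2, 4, 5, 6, 8, 9, from 1 to 15).

**Three steps most likely to fail, each with a fallback**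

Step 8 (the proposed photoredox coupling). Risks: the hindered captodative radical may add slowly to the β-phenyl enol ether, and bromide 10 may lose HBr to the 5-arylidene dioxolanone before it couples. The fallback uses known enolate chemistry and also bypasses step 6. It sets out from 8. Benzaldehyde and methyl nitroacetate are condensed (TiCl4, pyridine, THF; Knoevenagel) to methyl 2-nitro-3-phenylprop-2-enoate F1. The lithium enolate of 8 (LiN(iPr)2, THF, −78 °C) adds to F1 anti to the tert-butyl group, as in the established Michael additions of these dioxolanone enolates to nitroalkenes, to give the nitro ester (2S,5R)-2-tert-butyl-5-(3-methoxy-2-nitro-3-oxo-1-phenylpropyl)-5-{3-[(2R)-3-methyl-2,3-bis(triethylsilyloxy)butyl]-4-(triethylsilyloxy)benzyl}-1,3-dioxolan-4-one F2. An oxidative Nef reaction of its nitronate (KOtBu, 1 equiv, THF, −78 °C, then dimethyldioxirane in acetone) gives the α-keto ester, and the route is rejoined at 13.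

Step 4 (nickel/photoredox epoxide–aryl iodide coupling on a free ortho-iodophenol). Risks: the phenoxide may slow oxidative addition or bind nickel, and the free epoxy alcohol may open unproductively. The fallback sets out from 3 and 5 and replaces the light-driven in-situ epoxide opening by a zinc-driven thermal coupling of fully protected partners. Phenol 3 is silylated (Et3SiCl, imidazole, DMF) to (2S,5S)-2-tert-butyl-5-[3-iodo-4-(triethylsilyloxy)benzyl]-1,3-dioxolan-4-one F3. Epoxide 5 is opened with LiI/AcOH in THF to iodohydrin 6, now isolated, and silylated (Et3SiOTf, 2,6-lutidine) to (2S)-1-iodo-3-methyl-2,3-bis(triethylsilyloxy)butane F4. Reductive cross-electrophile coupling of F3 with F4 (NiI2, 4,4'-di-tert-butyl-2,2'-bipyridine, pyridine, zinc dust, DMPU, 60 °C) gives 8 directly, so step 5 is skipped and the route is rejoined at 8.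

Step 9 (one-pot ring switch and desilylation). Risks: retro-aldol cleavage of the transient γ-hydroxy-α-keto ester, incomplete opening of the hindered acetal, or acid-induced chroman formation from the phenol and the tertiary alcohol. The fallback sets out from 13 and replaces basic methanolysis by acidic hydrolysis followed by esterification. Aqueous acid (3 M HCl, dioxane, 40 °C) removes the silyl groups and the pivaldehyde acetal, and the freed hydroxy acid lactonises onto the keto ester to give (2R)-2-{3-[(2R)-2,3-dihydroxy-3-methylbutyl]-4-hydroxybenzyl}-4-hydroxy-5-oxo-3-phenyl-2,5-dihydrofuran-2-carboxylic acid F5. Fischer esterification (MeOH, cat. H2SO4, rt) then gives the target, rejoining at 15.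

**Further compounds**
F1 | step 8 | methyl 2-nitro-3-phenylprop-2-enoate (E/Z mixture) | COC(=O)C(=Cc1ccccc1)[N+](=O)[O-]
F2 | step 8 | (2S,5R)-2-tert-butyl-5-(3-methoxy-2-nitro-3-oxo-1-phenylpropyl)-5-{3-[(2R)-3-methyl-2,3-bis(triethylsilyloxy)butyl]-4-(triethylsilyloxy)benzyl}-1,3-dioxolan-4-one (epimer mixture in the side arm) | CC(C)(C)[C@@H]1OC(=O)[C@](C(c3ccccc3)C(C(=O)OC)[N+](=O)[O-])(Cc2ccc(O[Si](CC)(CC)CC)c(C[C@@H](O[Si](CC)(CC)CC)C(C)(C)O[Si](CC)(CC)CC)c2)O1
F3 | step 4 | (2S,5S)-2-tert-butyl-5-[3-iodo-4-(triethylsilyloxy)benzyl]-1,3-dioxolan-4-one | CC(C)(C)[C@@H]1OC(=O)[C@H](Cc2ccc(O[Si](CC)(CC)CC)c(I)c2)O1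
F4 | step 4 | (2S)-1-iodo-3-methyl-2,3-bis(triethylsilyloxy)butane | CC(C)(O[Si](CC)(CC)CC)[C@H](O[Si](CC)(CC)CC)CI
F5 | step 9 | (2R)-2-{3-[(2R)-2,3-dihydroxy-3-methylbutyl]-4-hydroxybenzyl}-4-hydroxy-5-oxo-3-phenyl-2,5-dihydrofuran-2-carboxylic acid | OC(=O)[C@]1(Cc2ccc(O)c(C[C@@H](O)C(C)(C)O)c2)OC(=O)C(O)=C1c1ccccc1
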